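**Retrosynthetic overview**
1. The (E,E)-diene is cut at the C=C next to the unmethylated pyran. This gives a Julia–Kocienski union of the enal of the 3-methyl half with the tetrazolyl sulfone of the other half, followed by loss of two MOM groups.
2. Structural feature: in each cyclohepta[b]pyran the seven-membered ring has the pyran oxygen O1 on C9a and a tropolone oxygen on C8, with only the C9 methine between them, and the methyl group on C5 next to C4a. Deleting C9 makes C8 and C9a neighbours and contracts the ring to the benzene ring of an 8-methoxy-5-methylchroman, so C9 is brought in last as a dihalocarbene carbon.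
3. Each seven-membered ring is made the same way: chroman, then Birch 4a,7-dihydro diene, then CBr2 addition and electrocyclic opening (9-bromodienone), then SeO2 at C7, then Zn.
4. Ring order in each half: benzene ring (bought), then dihydropyran (Mitsunobu closure of O1–C2 with inversion), then six-to-seven ring enlargement.
5. Stereocentres: C2/C3 come from a syn aldol, because inversion at C2 turns a syn chain into the trans pair. C2 of the other half comes from (S)-benzyl glycidyl ether.

Key step: step 12

Assumption: alkylation of the two unsymmetrical tropolones is drawn on O8. If O7 is alkylated as well, both regioisomers should behave alike afterwards and collapse to the same tropolone in step 34.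
Abbreviations: MOM = methoxymethyl, TBS = tert-butyldimethylsilyl, PT = 1-phenyl-1H-tetrazol-5-yl, DMP = Dess–Martin periodinane. C8a of the chromenes becomes C9a of the cyclohepta[b]pyrans.

**Aryl building block**

Step 1
Reactants: 1 2-methoxy-5-methylphenol
Product: 2 1-methoxy-2-(methoxymethoxy)-4-methylbenzene
Conditions: MOMCl, iPr2NEt, CH2Cl2, 0 °C → rt
Reagents that add atoms: chloromethyl methyl ether, COCCl
Why: O-Alkylation of the phenol (Williamson-type acetal ether formation) masks the acidic OH and installs the chelating group that directs the metalation in step 2.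

Step 2
Reactants: 2 1-methoxy-2-(methoxymethoxy)-4-methylbenzene
Product: 4 2-iodo-4-methoxy-3-(methoxymethoxy)-1-methylbenzene, via aryllithium 3 (not isolated)
Conditions: n-BuLi, TMEDA, Et2O, 0 °C → rt; I2, THF, −78 °C
Reagents that add atoms: iodine, [I][I]
Why: Directed ortho-metalation: the MOM group binds lithium better than the methoxy group and its only free ortho position is the carbon next to the methyl group (future C4a), so lithiation and iodine quench should place the halogen there.

**3-Methyl half**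

Step 3
Reactants: 5 (S)-4-benzyl-3-propanoyl-1,3-oxazolidin-2-one; 6 2-(benzyloxy)acetaldehyde
Product: 8 (S)-4-benzyl-3-[(2S,3S)-4-(benzyloxy)-3-hydroxy-2-methylbutanoyl]-1,3-oxazolidin-2-one, via boron enolate 7 (not isolated)
Conditions: Bu2BOTf, Et3N, CH2Cl2, 0 °C; 6, −78 → 0 °C; H2O2, MeOH, pH 7 buffer
Reagents that add atoms: none
Why: Evans syn aldol reaction: the (Z)-boron enolate 7 reacts through a closed chair transition state on the face turned away from the benzyl group of the auxiliary, which should set the (2S,3S) syn methyl–carbinol pair that becomes C3 and, after inversion in step 9, C2.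

Step 4
Reactants: 8 aldol adduct
Product: 9 (S)-4-benzyl-3-[(2S,3S)-4-(benzyloxy)-3-(TBS-oxy)-2-methylbutanoyl]-1,3-oxazolidin-2-one
Conditions: TBSOTf, 2,6-lutidine, CH2Cl2, 0 °C
Reagents that add atoms: tert-butyldimethylsilyl triflate, CC(C)(C)[Si](C)(C)OS(=O)(=O)C(F)(F)F
Why: Silyl triflate silylation of the hindered secondary alcohol blocks retro-aldol cleavage and keeps the oxygen inert towards hydride and organozinc chemistry.

Step 5
Reactants: 9 silylated imide
Product: 10 (2R,3S)-4-(benzyloxy)-3-(TBS-oxy)-2-methylbutan-1-ol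
Conditions: LiBH4, MeOH (1 equiv), THF, 0 °C
Reagents that add atoms: none
Why: Reductive removal of the auxiliary: borohydride attacks the exocyclic imide carbonyl and takes it down to the primary alcohol without touching either stereocentre.

Step 6
Reactants: 10 primary alcohol
Product: 11 {[(2S,3S)-1-(benzyloxy)-4-iodo-3-methylbutan-2-yl]oxy}(tert-butyl)dimethylsilane
Conditions: I2, PPh3, imidazole, CH2Cl2, 0 °C → rt
Reagents that add atoms: iodine, [I][I]
Why: Appel-type iodination: the alkoxyphosphonium salt of the primary alcohol is displaced by iodide in an SN2 reaction remote from the stereocentres.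

Step 7
Reactants: 11 alkyl iodide; 4 aryl iodide
Product: 13 {[(2S,3R)-1-(benzyloxy)-4-[3-methoxy-2-(methoxymethoxy)-6-methylphenyl]-3-methylbutan-2-yl]oxy}(tert-butyl)dimethylsilane, via alkylzinc iodide 12 (not isolated)
Conditions: Zn dust, LiCl, THF, 40 °C; then 4, Pd(OAc)2 (cat.), SPhos (cat.), THF, 50 °C
Reagents that add atoms: none
Why: Negishi coupling: zinc inserts into the primary carbon–iodine bond, and the bulky biarylphosphine lets palladium couple alkylzinc 12 with the doubly ortho-substituted aryl iodide faster than β-hydride elimination, forming the C4–C4a bond.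

Step 8
Reactants: 13 coupled MOM/TBS ether
Product: 14 2-[(2R,3S)-4-(benzyloxy)-3-hydroxy-2-methylbutyl]-6-methoxy-3-methylphenol
Conditions: HCl (cat.), MeOH, 45 °C
Reagents that add atoms: none
Why: Acid-catalysed methanolysis cleaves the aryl MOM acetal and the secondary silyl ether together, while the benzyl and methyl ethers are stable.

Step 9
Reactants: 14 phenol alcohol
Product: 15 (2R,3R)-2-[(benzyloxy)methyl]-8-methoxy-3,5-dimethyl-3,4-dihydro-2H-chromene
Conditions: PPh3, DIAD, THF, 0 °C → rt
Reagents that add atoms: none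
Why: Intramolecular Mitsunobu etherification: the phenol displaces the activated secondary alcohol in a 6-exo-tet SN2 closure with inversion, turning the (S)-carbinol into (2R) and so placing the C2 and C3 substituents trans.

Step 10
Reactants: 15 chroman
Product: 16 [(2R,3R)-8-methoxy-3,5-dimethyl-3,4,4a,7-tetrahydro-2H-chromen-2-yl]methanol (both C4a epimers)
Conditions: Li, NH3(l)/THF, t-BuOH, −78 → −33 °C
Reagents that add atoms: none
Why: Birch reduction: protonation at C7 and C4a is the only 1,4-mode that leaves both oxygens and the C5 methyl group on double bonds, the benzyl ether is cleaved by the same electrons, and the C4a centre (formed without control) is erased in step 13.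

Step 11
Reactants: 16 diene alcohol
Product: 17 tert-butyl{[(2R,3R)-8-methoxy-3,5-dimethyl-3,4,4a,7-tetrahydro-2H-chromen-2-yl]methoxy}dimethylsilane (both C4a epimers)
Conditions: TBSCl, imidazole, DMF, 0 °C → rt
Reagents that add atoms: tert-butyldimethylsilyl chloride, CC(C)(C)[Si](C)(C)Cl
Why: Silylation under imidazole buffering protects the alcohol from the carbene and the base of step 12 without exposing the acid-labile enediol diether to acid.

Step 12
Reactants: 17 Birch diene silyl ether; 18 tribromomethane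
Product: 20 (2R,3R)-9-bromo-2-(TBS-oxymethyl)-3,5-dimethyl-3,4,4a,7-tetrahydrocyclohepta[b]pyran-8(2H)-one (both C4a epimers), via dibromocyclopropane 19 (not isolated)
Conditions: KOtBu, pentane, −20 °C → rt
Reagents that add atoms: none
Why: KOtBu deprotonates 18 and loss of bromide gives singlet dibromocarbene, an electrophile that adds in one concerted [2+1] event to the most electron-rich alkene of 17, the tetrasubstituted C8=C8a enediol diether, to give 19. In 19 the endo carbon–bromine bond ionises while the C8–C8a bond breaks in a disrotatory two-electron electrocyclic opening pushed by both oxygens, and the freed bromide takes the O-methyl group from the resulting 2-bromo-1,3-dioxyallyl cation by SN2 attack, which leaves the C8 ketone and the C9(Br)=C9a–O1 vinylogous ester (old C8a is now C9a, the carbene carbon is C9). The closest known reaction type is the dihalocarbene ring expansion of Birch-derived alkoxycyclohexa-1,4-dienes to halocycloheptadienones and tropones. The seven-membered ring is closed by one-carbon enlargement of the six-membered ring (C8–C9 and C9–C9a made, C8–C8a lost), not by an end-to-end cyclisation. No lasting stereocentre is created, since the two cyclopropane centres vanish on opening, C2 and C3 are spectators and the C4a mixture is carried on to step 13. The step needs the carbene to choose the dialkoxy alkene over the C5=C6 alkene, which the two donor oxygens secure, and dealkylation at methyl instead of C2, which the unhindered methyl carbon secures; base is kept close to one equivalent per carbene so that 20 is not enolised.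

Step 13
Reactants: 20 bromodienone
Product: 22 (2R,3R)-9-bromo-2-(TBS-oxymethyl)-8-hydroxy-3,5-dimethyl-3,4-dihydrocyclohepta[b]pyran-7(2H)-one, via 7,8-dione 21 (not isolated)
Conditions: SeO2, KH2PO4, 1,4-dioxane, 90 °C
Reagents that add atoms: selenium dioxide, O=[Se]=O
Why: Riley oxidation: the C7 methylene, activated by both the C8 ketone and the C5=C6 alkene, is oxidised to the 7,8-dione 21, whose C4a hydrogen shifts to oxygen at once because the enol is an aromatic tropolone, which also removes the C4a stereocentre.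

Step 14
Reactants: 22 bromotropolone
Product: 23 (2R,3R)-2-(TBS-oxymethyl)-8-hydroxy-3,5-dimethyl-3,4-dihydrocyclohepta[b]pyran-7(2H)-one
Conditions: Zn dust, AcOH, THF, rt
Reagents that add atoms: none
Why: Zinc reduction of an α-halo carbonyl compound: in its 8-oxo tautomer 22 carries bromine α to the carbonyl group, so two-electron transfer expels bromide and acetic acid protonates C9.

Step 15
Reactants: 23 tropolone silyl ether
Product: 24 (2R,3R)-8-hydroxy-2-(hydroxymethyl)-3,5-dimethyl-3,4-dihydrocyclohepta[b]pyran-7(2H)-one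
Conditions: HCl (cat.), MeOH, rt
Reagents that add atoms: none
Why: Acid-catalysed methanolysis of the primary silyl ether, to which the tropolone is inert.

Step 16
Reactants: 24 tropolone alcohol
Product: 25 (2R,3R)-2-(hydroxymethyl)-8-(methoxymethoxy)-3,5-dimethyl-3,4-dihydrocyclohepta[b]pyran-7(2H)-one
Conditions: MOMCl (1.05 equiv), iPr2NEt, CH2Cl2, −20 → 0 °C
Reagents that add atoms: chloromethyl methyl ether, COCCl
Why: Chemoselective O-alkylation: only the acidic tropolone OH is ionised by the amine, so one equivalent of MOMCl should be taken up by the tropolonate and not by the neutral primary alcohol.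

Step 17
Reactants: 25 MOM-protected alcohol
Product: 26 (2R,3R)-8-(methoxymethoxy)-3,5-dimethyl-7-oxo-2,3,4,7-tetrahydrocyclohepta[b]pyran-2-carbaldehyde
Conditions: DMP, pyridine, CH2Cl2, 0 °C → rt
Reagents that add atoms: none
Why: Dess–Martin oxidation stops at the aldehyde under nearly neutral conditions, which should spare the acetal and the configuration at C2.

Step 18
Reactants: 26 aldehyde; 27 (triphenylphosphoranylidene)acetaldehyde
Product: 28 (2E)-3-[(2R,3R)-8-(methoxymethoxy)-3,5-dimethyl-7-oxo-2,3,4,7-tetrahydrocyclohepta[b]pyran-2-yl]prop-2-enal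
Conditions: toluene, 60 °C
Reagents that add atoms: none
Why: Wittig olefination with a stabilised ylide should give the (E)-enal, and the α-oxygenated aldehyde 26 reacts faster than the conjugated product, which limits double homologation.

**Unmethylated half**

Step 19
Reactants: 29 (S)-benzyl glycidyl ether; 30 trimethylsulfonium iodide
Product: 31 (S)-1-(benzyloxy)but-3-en-2-ol
Conditions: n-BuLi, THF, −10 °C → rt
Reagents that add atoms: none
Why: Sulfonium ylide homologation of a terminal epoxide: the methylide opens 29 at its CH2 terminus and further base eliminates dimethyl sulfide, giving the allylic alcohol with the C–O stereocentre untouched.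

Step 20
Reactants: 31 allylic alcohol
Product: 32 {[(2S)-1-(benzyloxy)but-3-en-2-yl]oxy}(tert-butyl)dimethylsilane
Conditions: TBSCl, imidazole, DMF, rt
Reagents that add atoms: tert-butyldimethylsilyl chloride, CC(C)(C)[Si](C)(C)Cl
Why: Standard silylation keeps the hydroxyl group from consuming borane and from binding palladium in step 21.

Step 21
Reactants: 32 silyl ether alkene; 4 aryl iodide
Product: 34 {[(2S)-1-(benzyloxy)-4-[3-methoxy-2-(methoxymethoxy)-6-methylphenyl]butan-2-yl]oxy}(tert-butyl)dimethylsilane, via B-alkyl-9-BBN 33 (not isolated)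
Conditions: 9-BBN-H, THF, rt; then 4, Pd(OAc)2 (cat.), SPhos (cat.), K3PO4, H2O, THF, 60 °C
Reagents that add atoms: none
Why: Hydroboration and B-alkyl Suzuki–Miyaura coupling: 9-BBN-H places boron on the terminal carbon and borane 33 transfers its primary alkyl group to aryl iodide 4, forming the C4–C4a bond of this half.

Step 22
Reactants: 34 coupled MOM/TBS ether
Product: 35 2-[(3S)-4-(benzyloxy)-3-hydroxybutyl]-6-methoxy-3-methylphenol
Conditions: HCl (cat.), MeOH, 45 °C
Reagents that add atoms: none
Why: Acid-catalysed methanolysis removes the MOM acetal and the secondary silyl ether together, as in step 8.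

Step 23
Reactants: 35 phenol alcohol
Product: 36 (2R)-2-[(benzyloxy)methyl]-8-methoxy-5-methyl-3,4-dihydro-2H-chromene
Conditions: PPh3, DIAD, THF, 0 °C → rt
Reagents that add atoms: none
Why: Intramolecular Mitsunobu etherification closes the pyran in a 6-exo-tet SN2 reaction with inversion, so the (S)-carbinol from the glycidyl ether becomes (2R).

Step 24
Reactants: 36 chroman
Product: 37 [(2R)-8-methoxy-5-methyl-3,4,4a,7-tetrahydro-2H-chromen-2-yl]methanol (both C4a epimers)
Conditions: Li, NH3(l)/THF, t-BuOH, −78 → −33 °C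
Reagents that add atoms: none
Why: Birch reduction with the same regiochemical logic as step 10 (hydrogen added at C4a and C7) and concurrent reductive debenzylation.

Step 25
Reactants: 37 diene alcohol
Product: 38 tert-butyl{[(2R)-8-methoxy-5-methyl-3,4,4a,7-tetrahydro-2H-chromen-2-yl]methoxy}dimethylsilane (both C4a epimers)
Conditions: TBSCl, imidazole, DMF, 0 °C → rt
Reagents that add atoms: tert-butyldimethylsilyl chloride, CC(C)(C)[Si](C)(C)Cl
Why: Buffered silylation protects the alcohol before the carbene step without hydrolysing the enediol diether.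

Step 26
Reactants: 38 Birch diene silyl ether; 18 tribromomethane
Product: 40 (2R)-9-bromo-2-(TBS-oxymethyl)-5-methyl-3,4,4a,7-tetrahydrocyclohepta[b]pyran-8(2H)-one (both C4a epimers), via dibromocyclopropane 39 (not isolated)
Conditions: KOtBu, pentane, −20 °C → rt
Reagents that add atoms: none
Why: Dibromocarbene addition to the dialkoxy alkene followed by disrotatory cyclopropane opening and bromide-induced demethylation enlarges the ring exactly as in step 12.

Step 27
Reactants: 40 bromodienone
Product: 42 (2R)-9-bromo-2-(TBS-oxymethyl)-8-hydroxy-5-methyl-3,4-dihydrocyclohepta[b]pyran-7(2H)-one, via 7,8-dione 41 (not isolated)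
Conditions: SeO2, KH2PO4, 1,4-dioxane, 90 °C
Reagents that add atoms: selenium dioxide, O=[Se]=O
Why: Riley oxidation of the doubly activated C7 methylene and tautomerisation of dione 41 to the aromatic tropolone, as in step 13.

Step 28
Reactants: 42 bromotropolone
Product: 43 (2R)-2-(TBS-oxymethyl)-8-hydroxy-5-methyl-3,4-dihydrocyclohepta[b]pyran-7(2H)-one
Conditions: Zn dust, AcOH, THF, rt
Reagents that add atoms: none
Why: Zinc reduction of the α-bromo carbonyl tautomer replaces the C9 bromine by hydrogen, as in step 14.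

Step 29
Reactants: 43 tropolone silyl ether
Product: 44 (2R)-8-hydroxy-2-(hydroxymethyl)-5-methyl-3,4-dihydrocyclohepta[b]pyran-7(2H)-one
Conditions: HCl (cat.), MeOH, rt
Reagents that add atoms: none
Why: Acid-catalysed methanolysis of the primary silyl ether.

Step 30
Reactants: 44 tropolone alcohol
Product: 45 (2R)-2-(hydroxymethyl)-8-(methoxymethoxy)-5-methyl-3,4-dihydrocyclohepta[b]pyran-7(2H)-one
Conditions: MOMCl (1.05 equiv), iPr2NEt, CH2Cl2, −20 → 0 °C
Reagents that add atoms: chloromethyl methyl ether, COCCl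
Why: Chemoselective O-alkylation of the ionised tropolone in the presence of the neutral primary alcohol, as in step 16.

Step 31
Reactants: 45 MOM-protected alcohol
Product: 46 (2R)-8-(methoxymethoxy)-5-methyl-2-[(PT-sulfanyl)methyl]-3,4-dihydrocyclohepta[b]pyran-7(2H)-one
Conditions: 1-phenyl-1H-tetrazole-5-thiol, PPh3, DIAD, THF, 0 °C → rt
Reagents that add atoms: 1-phenyl-1H-tetrazole-5-thiol, Sc1nnnn1-c1ccccc1
Why: Mitsunobu thioetherification: the acidic thiol displaces the activated primary alcohol and C2 is not involved.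

Step 32
Reactants: 46 sulfide
Product: 47 (2R)-8-(methoxymethoxy)-5-methyl-2-[(PT-sulfonyl)methyl]-3,4-dihydrocyclohepta[b]pyran-7(2H)-one
Conditions: (NH4)6Mo7O24·4H2O (cat.), 30% H2O2, EtOH, 0 °C → rt
Reagents that add atoms: hydrogen peroxide, OO
Why: Molybdate-catalysed peroxide oxidation takes the sulfide to the sulfone, and the electron-poor alkoxytropone ring should not be attacked by this electrophilic oxidant.

**Union and end game**

Step 33
Reactants: 47 PT sulfone; 28 enal
Product: 49 bis-MOM ether of the target: (2R,3R)-8-(methoxymethoxy)-2-{(1E,3E)-4-[(2R)-8-(methoxymethoxy)-5-methyl-7-oxo-2,3,4,7-tetrahydrocyclohepta[b]pyran-2-yl]buta-1,3-dien-1-yl}-3,5-dimethyl-3,4-dihydrocyclohepta[b]pyran-7(2H)-one, via potassiated sulfone 48 (not isolated)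
Conditions: KN(SiMe3)2 added last to 47 + 28, THF, −78 °C → rt
Reagents that add atoms: none
Why: Julia–Kocienski olefination: carbanion 48 adds to the enal, Smiles transfer of the tetrazole and loss of SO2 and tetrazolone should give the new alkene as its (E) isomer, as is usual with conjugated aldehydes, and adding the base to the mixture of both partners keeps the carbanion short-lived so that addition outruns expulsion of the β ring oxygen.

Step 34
Reactants: 49 bis-MOM ether
Product: 50 target, (2R,3R)-8-hydroxy-2-{(1E,3E)-4-[(2R)-8-hydroxy-5-methyl-7-oxo-2,3,4,7-tetrahydrocyclohepta[b]pyran-2-yl]buta-1,3-dien-1-yl}-3,5-dimethyl-3,4-dihydrocyclohepta[b]pyran-7(2H)-one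
Conditions: camphorsulfonic acid (cat.), MeOH–CH2Cl2, 0 °C → rt
Reagents that add atoms: none
Why: Acid-catalysed acetal exchange: protonation of the tropone oxygen makes the tropolone an excellent leaving group for the methoxymethyl cation, so both MOM groups should fall under acid too mild to ionise the dienylic C2–O1 bonds.

**Compound list**
1 | 2-methoxy-5-methylphenol | COc1ccc(C)cc1O | starting material
2 | 1-methoxy-2-(methoxymethoxy)-4-methylbenzene | COCOc1cc(C)ccc1OC | intermediate
3 | [3-methoxy-2-(methoxymethoxy)-6-methylphenyl]lithium | COCOc1c([Li])c(C)ccc1OC | intermediate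
4 | 2-iodo-4-methoxy-3-(methoxymethoxy)-1-methylbenzene | COCOc1c(I)c(C)ccc1OC | intermediate
5 | (S)-4-benzyl-3-propanoyl-1,3-oxazolidin-2-one | CCC(=O)N1[C@@H](Cc2ccccc2)COC1=O | starting material
6 | 2-(benzyloxy)acetaldehyde | O=CCOCc1ccccc1 | starting material
7 | (Z)-dibutylboron enolate of 5 | C/C=C(\OB(CCCC)CCCC)N1[C@@H](Cc2ccccc2)COC1=O | intermediate
8 | (S)-4-benzyl-3-[(2S,3S)-4-(benzyloxy)-3-hydroxy-2-methylbutanoyl]-1,3-oxazolidin-2-one | O=C1OC[C@H](Cc2ccccc2)N1C(=O)[C@@H](C)[C@H](O)COCc1ccccc1 | intermediate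
9 | TBS ether of 8, (2S,3S) | O=C1OC[C@H](Cc2ccccc2)N1C(=O)[C@@H](C)[C@H](O[Si](C)(C)C(C)(C)C)COCc1ccccc1 | intermediate
10 | (2R,3S)-4-(benzyloxy)-3-(TBS-oxy)-2-methylbutan-1-ol | OC[C@@H](C)[C@H](O[Si](C)(C)C(C)(C)C)COCc1ccccc1 | intermediate
11 | {[(2S,3S)-1-(benzyloxy)-4-iodo-3-methylbutan-2-yl]oxy}(tert-butyl)dimethylsilane | IC[C@@H](C)[C@H](O[Si](C)(C)C(C)(C)C)COCc1ccccc1 | intermediate
12 | [(2S,3S)-4-(benzyloxy)-3-(TBS-oxy)-2-methylbutyl]zinc iodide | I[Zn]C[C@@H](C)[C@H](O[Si](C)(C)C(C)(C)C)COCc1ccccc1 | intermediate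
13 | {[(2S,3R)-1-(benzyloxy)-4-[3-methoxy-2-(methoxymethoxy)-6-methylphenyl]-3-methylbutan-2-yl]oxy}(tert-butyl)dimethylsilane | COCOc1c(C[C@@H](C)[C@H](O[Si](C)(C)C(C)(C)C)COCc2ccccc2)c(C)ccc1OC | intermediate
14 | 2-[(2R,3S)-4-(benzyloxy)-3-hydroxy-2-methylbutyl]-6-methoxy-3-methylphenol | COc1ccc(C)c(C[C@@H](C)[C@H](O)COCc2ccccc2)c1O | intermediate
15 | (2R,3R)-2-[(benzyloxy)methyl]-8-methoxy-3,5-dimethyl-3,4-dihydro-2H-chromene | COc1ccc(C)c2C[C@@H](C)[C@H](COCc3ccccc3)Oc12 | intermediate
16 | [(2R,3R)-8-methoxy-3,5-dimethyl-3,4,4a,7-tetrahydro-2H-chromen-2-yl]methanol, C4a epimers | CC1=CCC(OC)=C2C1C[C@@H](C)[C@H](CO)O2 | intermediate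
17 | TBS ether of 16 (key-step precursor), C4a epimers | CC1=CCC(OC)=C2C1C[C@@H](C)[C@H](CO[Si](C)(C)C(C)(C)C)O2 | intermediate
18 | tribromomethane | BrC(Br)Br | starting material
19 | dibromocyclopropane across C8–C8a of 17 | CC1=CCC2(OC)C(Br)(Br)C23O[C@@H](CO[Si](C)(C)C(C)(C)C)[C@H](C)CC13 | intermediate
20 | (2R,3R)-9-bromo-2-(TBS-oxymethyl)-3,5-dimethyl-3,4,4a,7-tetrahydrocyclohepta[b]pyran-8(2H)-one, C4a epimers | CC1=CCC(=O)C(Br)=C2C1C[C@@H](C)[C@H](CO[Si](C)(C)C(C)(C)C)O2 | intermediate
21 | (2R,3R)-9-bromo-2-(TBS-oxymethyl)-3,5-dimethyl-3,4-dihydro-2H-cyclohepta[b]pyran-7,8(4aH)-dione | CC1=CC(=O)C(=O)C(Br)=C2C1C[C@@H](C)[C@H](CO[Si](C)(C)C(C)(C)C)O2 | intermediate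
22 | (2R,3R)-9-bromo-2-(TBS-oxymethyl)-8-hydroxy-3,5-dimethyl-3,4-dihydrocyclohepta[b]pyran-7(2H)-one | CC1=CC(=O)C(O)=C(Br)C2=C1C[C@@H](C)[C@H](CO[Si](C)(C)C(C)(C)C)O2 | intermediate
23 | (2R,3R)-2-(TBS-oxymethyl)-8-hydroxy-3,5-dimethyl-3,4-dihydrocyclohepta[b]pyran-7(2H)-one | CC1=CC(=O)C(O)=CC2=C1C[C@@H](C)[C@H](CO[Si](C)(C)C(C)(C)C)O2 | intermediate
24 | (2R,3R)-8-hydroxy-2-(hydroxymethyl)-3,5-dimethyl-3,4-dihydrocyclohepta[b]pyran-7(2H)-one | CC1=CC(=O)C(O)=CC2=C1C[C@@H](C)[C@H](CO)O2 | intermediate
25 | (2R,3R)-2-(hydroxymethyl)-8-(methoxymethoxy)-3,5-dimethyl-3,4-dihydrocyclohepta[b]pyran-7(2H)-one | CC1=CC(=O)C(OCOC)=CC2=C1C[C@@H](C)[C@H](CO)O2 | intermediate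
26 | (2R,3R)-8-(methoxymethoxy)-3,5-dimethyl-7-oxo-2,3,4,7-tetrahydrocyclohepta[b]pyran-2-carbaldehyde | CC1=CC(=O)C(OCOC)=CC2=C1C[C@@H](C)[C@H](C=O)O2 | intermediate
27 | (triphenylphosphoranylidene)acetaldehyde | O=CC=P(c1ccccc1)(c1ccccc1)c1ccccc1 | starting material
28 | (2E)-3-[(2R,3R)-8-(methoxymethoxy)-3,5-dimethyl-7-oxo-2,3,4,7-tetrahydrocyclohepta[b]pyran-2-yl]prop-2-enal | CC1=CC(=O)C(OCOC)=CC2=C1C[C@@H](C)[C@H](/C=C/C=O)O2 | intermediate
29 | (S)-benzyl glycidyl ether | C1O[C@@H]1COCc2ccccc2 | starting material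
30 | trimethylsulfonium iodide | C[S+](C)C.[I-] | starting material
31 | (S)-1-(benzyloxy)but-3-en-2-ol | C=C[C@H](O)COCc1ccccc1 | intermediate
32 | {[(2S)-1-(benzyloxy)but-3-en-2-yl]oxy}(tert-butyl)dimethylsilane | C=C[C@H](O[Si](C)(C)C(C)(C)C)COCc1ccccc1 | intermediate
33 | 9-[(3S)-4-(benzyloxy)-3-(TBS-oxy)butyl]-9-borabicyclo[3.3.1]nonane | C1CCC2CCCC1B2CC[C@H](O[Si](C)(C)C(C)(C)C)COCc1ccccc1 | intermediate
34 | {[(2S)-1-(benzyloxy)-4-[3-methoxy-2-(methoxymethoxy)-6-methylphenyl]butan-2-yl]oxy}(tert-butyl)dimethylsilane | COCOc1c(CC[C@H](O[Si](C)(C)C(C)(C)C)COCc2ccccc2)c(C)ccc1OC | intermediate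
35 | 2-[(3S)-4-(benzyloxy)-3-hydroxybutyl]-6-methoxy-3-methylphenol | COc1ccc(C)c(CC[C@H](O)COCc2ccccc2)c1O | intermediate
36 | (2R)-2-[(benzyloxy)methyl]-8-methoxy-5-methyl-3,4-dihydro-2H-chromene | COc1ccc(C)c2CC[C@H](COCc3ccccc3)Oc12 | intermediate
37 | [(2R)-8-methoxy-5-methyl-3,4,4a,7-tetrahydro-2H-chromen-2-yl]methanol, C4a epimers | CC1=CCC(OC)=C2C1CC[C@H](CO)O2 | intermediate
38 | TBS ether of 37, C4a epimers | CC1=CCC(OC)=C2C1CC[C@H](CO[Si](C)(C)C(C)(C)C)O2 | intermediate
39 | dibromocyclopropane across C8–C8a of 38 | CC1=CCC2(OC)C(Br)(Br)C23O[C@@H](CO[Si](C)(C)C(C)(C)C)CCC13 | intermediate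
40 | (2R)-9-bromo-2-(TBS-oxymethyl)-5-methyl-3,4,4a,7-tetrahydrocyclohepta[b]pyran-8(2H)-one, C4a epimers | CC1=CCC(=O)C(Br)=C2C1CC[C@H](CO[Si](C)(C)C(C)(C)C)O2 | intermediate
41 | (2R)-9-bromo-2-(TBS-oxymethyl)-5-methyl-3,4-dihydro-2H-cyclohepta[b]pyran-7,8(4aH)-dione | CC1=CC(=O)C(=O)C(Br)=C2C1CC[C@H](CO[Si](C)(C)C(C)(C)C)O2 | intermediate
42 | (2R)-9-bromo-2-(TBS-oxymethyl)-8-hydroxy-5-methyl-3,4-dihydrocyclohepta[b]pyran-7(2H)-one | CC1=CC(=O)C(O)=C(Br)C2=C1CC[C@H](CO[Si](C)(C)C(C)(C)C)O2 | intermediate
43 | (2R)-2-(TBS-oxymethyl)-8-hydroxy-5-methyl-3,4-dihydrocyclohepta[b]pyran-7(2H)-one | CC1=CC(=O)C(O)=CC2=C1CC[C@H](CO[Si](C)(C)C(C)(C)C)O2 | intermediate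
44 | (2R)-8-hydroxy-2-(hydroxymethyl)-5-methyl-3,4-dihydrocyclohepta[b]pyran-7(2H)-one | CC1=CC(=O)C(O)=CC2=C1CC[C@H](CO)O2 | intermediate
45 | (2R)-2-(hydroxymethyl)-8-(methoxymethoxy)-5-methyl-3,4-dihydrocyclohepta[b]pyran-7(2H)-one | CC1=CC(=O)C(OCOC)=CC2=C1CC[C@H](CO)O2 | intermediate
46 | (2R)-8-(methoxymethoxy)-5-methyl-2-[(PT-sulfanyl)methyl]-3,4-dihydrocyclohepta[b]pyran-7(2H)-one | CC1=CC(=O)C(OCOC)=CC2=C1CC[C@H](CSc3nnnn3-c3ccccc3)O2 | intermediate
47 | (2R)-8-(methoxymethoxy)-5-methyl-2-[(PT-sulfonyl)methyl]-3,4-dihydrocyclohepta[b]pyran-7(2H)-one | CC1=CC(=O)C(OCOC)=CC2=C1CC[C@H](CS(=O)(=O)c3nnnn3-c3ccccc3)O2 | intermediate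
48 | potassium salt of the α-sulfonyl carbanion of 47 | CC1=CC(=O)C(OCOC)=CC2=C1CC[C@H]([CH-]S(=O)(=O)c3nnnn3-c3ccccc3)O2.[K+] | intermediate
49 | bis-MOM ether of the target, (2R,3R), (2R), (1E,3E) | CC1=CC(=O)C(OCOC)=CC2=C1C[C@@H](C)[C@H](/C=C/C=C/[C@H]3CCC4=C(O3)C=C(OCOC)C(=O)C=C4C)O2 | intermediate
50 | CNP0332980.1 | Cc1cc(=O)c(O)cc2c1C[C@@H](C)[C@H](/C=C/C=C/[C@H]1CCc3c(C)cc(=O)c(O)cc3O1)O2 | target

**Totals**
Total step count: 34. Longest linear sequence: 18 steps (steps 3–18, then 33 and 34).

**Steps most likely to fail**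

1. Step 12 (key step).
   - What may go wrong: part of the carbene may add to the trisubstituted C5=C6 alkene. Surplus butoxide may also enolise the product and drive loss of HBr, so that the oxidation handle at C7 is lost.
   - Fallback: separate cyclopropanation from ring opening and keep strong base out of the opening. Setting out from 17, dichlorocarbene made under phase transfer (CHCl3, 50% aq NaOH, BnEt3NCl, 0 °C) would give the more slowly ionising dichlorocyclopropane F1, which can be purified. Heating it in pyridine (90 °C) would open the ring while pyridine takes the O-methyl group, giving the 9-chlorodienone F2. SeO2 as in step 13 would give the 9-chlorotropolone F3. Hydrogenolysis (H2, Pd/C, NaOAc, MeOH) would come back to the route at 23.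

2. Step 13.
   - What may go wrong: selenium dioxide may dehydrogenate across C7 and C4a instead of transferring oxygen, may attack the allylic C5 methyl group, or may cause loss of the silyl ether through the acid it forms.
   - Fallback: two-stage oxygenation through the enolate. Setting out from 20, KN(SiMe3)2 (THF, −78 °C) and 2-(phenylsulfonyl)-3-phenyloxaziridine would give the 7-hydroxy ketone F4. Dess–Martin oxidation would give dione 21, which tautomerises, and the route is rejoined at 22.

3. Step 33.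
   - What may go wrong: the metalated sulfone may expel the β ring oxygen (opening of the pyran), the base may deprotonate the vinylogously acidic ring methyl groups, and the geometry of the new alkene may erode.
   - Fallback: form the central C–C single bond of the diene by cross-coupling, so that no carbanion ever sits next to C2. Setting out from 26, Takai olefination (CHI3, CrCl2, THF, 0 °C) would give the (E)-vinyl iodide F5. Setting out from 45, Dess–Martin oxidation would give the aldehyde F6, and Bu3SnCHBr2, CrCl2 and LiI (THF–DMF) would turn it into the (E)-vinylstannane F7. Stille coupling of the two (Pd2(dba)3, AsPh3, NMP, rt) keeps both alkene geometries and comes back to the route at 49.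

**Further compounds**
F1 | step 12 | dichlorocyclopropane across C8–C8a of 17, (2R,3R) | CC1=CCC2(OC)C(Cl)(Cl)C23O[C@@H](CO[Si](C)(C)C(C)(C)C)[C@H](C)CC13
F2 | step 12 | (2R,3R)-9-chloro-2-(TBS-oxymethyl)-3,5-dimethyl-3,4,4a,7-tetrahydrocyclohepta[b]pyran-8(2H)-one | CC1=CCC(=O)C(Cl)=C2C1C[C@@H](C)[C@H](CO[Si](C)(C)C(C)(C)C)O2
F3 | step 12 | (2R,3R)-9-chloro-2-(TBS-oxymethyl)-8-hydroxy-3,5-dimethyl-3,4-dihydrocyclohepta[b]pyran-7(2H)-one | CC1=CC(=O)C(O)=C(Cl)C2=C1C[C@@H](C)[C@H](CO[Si](C)(C)C(C)(C)C)O2
F4 | step 13 | (2R,3R)-9-bromo-7-hydroxy-2-(TBS-oxymethyl)-3,5-dimethyl-3,4,4a,7-tetrahydrocyclohepta[b]pyran-8(2H)-one | CC1=CC(O)C(=O)C(Br)=C2C1C[C@@H](C)[C@H](CO[Si](C)(C)C(C)(C)C)O2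
F5 | step 33 | (2R,3R)-2-[(E)-2-iodoethenyl]-8-(methoxymethoxy)-3,5-dimethyl-3,4-dihydrocyclohepta[b]pyran-7(2H)-one | CC1=CC(=O)C(OCOC)=CC2=C1C[C@@H](C)[C@H](/C=C/I)O2
F6 | step 33 | (2R)-8-(methoxymethoxy)-5-methyl-7-oxo-2,3,4,7-tetrahydrocyclohepta[b]pyran-2-carbaldehyde | CC1=CC(=O)C(OCOC)=CC2=C1CC[C@H](C=O)O2
F7 | step 33 | (2R)-8-(methoxymethoxy)-5-methyl-2-[(E)-2-(tributylstannyl)ethenyl]-3,4-dihydrocyclohepta[b]pyran-7(2H)-one | CC1=CC(=O)C(OCOC)=CC2=C1CC[C@H](/C=C/[Sn](CCCC)(CCCC)CCCC)O2
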